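**Retrosynthetic overview** (abietane numbering: C10 quaternary with methyl C20; C1–C3 acid chain; C5 bearing isopropenyl C4/C18/C19; C6; C7=O; arene C8, C9, C11–C14)
1. Target 25 ⇐ lactone hydrolysis and chelation-controlled 14-O-demethylation of tricyclic keto-lactone 23.
2. Ring B (C5–C6–C7–C8–C9–C10) ⇐ C6–C7 bond by Ni(0)-catalysed redox-neutral intramolecular 1,2-hydroacylation of the 2,3-disubstituted diene in 22 by the C8 aldehyde. Enabling feature: the homoallylic aryl ketone C7(=O)–C6H2–C5H–C4(CH3)=C19H2 is the retron of aldehyde plus C6H2=C5–C4(CH3)=C19H2, and 11-OH with the C3 acid can be tied as a seven-membered lactone that holds C20 axial and relays C10 to C5.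
3. 22 ⇐ ethylene enyne metathesis of propynyl aldehyde 21 ⇐ Rieche formylation (C8) of lactone 20 ⇐ lactonisation of phenol acid 19.
4. C10 and its arms ⇐ NHC–Cu conjugate addition of the aryl-aluminium from 8 to 3-methylcyclopentenone with enolate trapping (13); ozonolysis opens the cyclopentene into the C3 acid and the C5 aldehyde (15), which is homologated to the propynyl group (18).
5. Arene 7 from 1,3-dimethoxybenzene by two directed metalations. Ring order: arene (present) → temporary lactone ring (step 10) → ring B (step 13).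

Key step: step 13

Assumption: the ligand enantiomer in step 5 is chosen to give the (S)-configured quaternary centre C10; if induction is opposite, the mirror-image ligand is used.
Abbreviation: Ar = 4-isopropyl-3,5-dimethoxy-2-(methoxymethoxy)phenyl.

Step 1
Reactants: 1 1,3-dimethoxybenzene
Product: 3 2-(2,6-dimethoxyphenyl)propan-2-ol, via (2,6-dimethoxyphenyl)lithium 2 (not isolated)
Conditions: n-BuLi, THF, 0 °C → rt; acetone, −78 °C → rt; aq NH4Cl
Reagents that add atoms: acetone, CC(C)=O
Why: Directed ortho-metalation at C2 between the two methoxy groups followed by 1,2-addition of the aryllithium to acetone should give the tertiary benzylic alcohol.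

Step 2
Reactants: 3 2-(2,6-dimethoxyphenyl)propan-2-ol
Product: 4 2-isopropyl-1,3-dimethoxybenzene
Conditions: Et3SiH, TFA, CH2Cl2, 0 °C → rt
Reagents that add atoms: none
Why: Ionic hydrogenation (silane/TFA) should reduce the tertiary benzylic alcohol through the methoxy-stabilised cumyl cation to the isopropyl group.

Step 3
Reactants: 4 2-isopropyl-1,3-dimethoxybenzene
Product: 7 3-isopropyl-2,4-dimethoxyphenol, via (3-isopropyl-2,4-dimethoxyphenyl)lithium 5 (not isolated), via dimethyl arylboronate 6 (not isolated)
Conditions: n-BuLi, TMEDA, Et2O, 0 °C → rt; B(OMe)3, −78 °C → rt; H2O2, AcOH, 0 °C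
Reagents that add atoms: hydrogen peroxide, OO
Why: Directed ortho-metalation next to a methoxy group (the two open ortho positions are equivalent), borylation and oxidative C–B to C–O conversion should install the phenol that becomes O-11.

Step 4
Reactants: 7 3-isopropyl-2,4-dimethoxyphenol
Product: 8 2-isopropyl-1,3-dimethoxy-4-(methoxymethoxy)benzene
Conditions: MOMCl, i-Pr2NEt, CH2Cl2, 0 °C → rt
Reagents that add atoms: chloromethyl methyl ether, COCCl
Why: O-Alkylation of the phenol should give the MOM ether, a strong directing group for the next metalation that is removable by mild acid.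

Step 5
Reactants: 8 2-isopropyl-1,3-dimethoxy-4-(methoxymethoxy)benzene; 9 3-methylcyclopent-2-en-1-one
Product: 13 (S)-{[3-Ar-3-methylcyclopent-1-en-1-yl]oxy}trimethylsilane, via aryllithium 10 (not isolated), via aryl(dimethyl)aluminium 11 (not isolated), via aluminium enolate 12 (not isolated)
Conditions: s-BuLi, THF, −78 → −20 °C; Me2AlCl, −78 °C → rt; 9, chiral bidentate sulfonate NHC–Ag(I) complex (2.5 mol%), Cu(OTf)2 (5 mol%), THF, −30 °C; TMSOTf, −30 → 0 °C; cold aq NaHCO3
Reagents that add atoms: trimethylsilyl triflate, C[Si](C)(C)OS(=O)(=O)C(F)(F)F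
Why: MOM-directed ortho-lithiation at the future C9, Li-to-Al transmetalation and NHC–Cu-catalysed enantioselective conjugate addition (aryl transferred in preference to methyl) to the β-methyl enone should create C10 with the configuration fixed by the chiral ligand, and O-silylation of the regiodefined aluminium enolate keeps the double bond on the C5 side.

Step 6
Reactants: 13 silyl enol ether
Product: 15 (R)-4-Ar-4-methyl-5-oxopentanoic acid, via trimethylsilyl ester aldehyde 14 (not isolated)
Conditions: O3, CH2Cl2–MeOH (4:1), −78 °C (Sudan Red 7B end point); Me2S, −78 °C → rt; aqueous work-up (pH 4)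
Reagents that add atoms: ozone, [O-][O+]=O
Why: Ozonolysis of the electron-rich silyl enol ether (faster than attack on the arene) should cleave C3=C5 to give the C3 acid after silyl ester hydrolysis and the non-enolisable C5 aldehyde, leaving C10 untouched.

Step 7
Reactants: 15 (R)-4-Ar-4-methyl-5-oxopentanoic acid
Product: 16 (S)-4-Ar-4-methylhex-5-ynoic acid
Conditions: dimethyl (1-diazo-2-oxopropyl)phosphonate, K2CO3 (3 equiv), MeOH, 0 °C → rt; then pH 3
Reagents that add atoms: dimethyl (1-diazo-2-oxopropyl)phosphonate, CC(=O)C(=[N+]=[N-])P(=O)(OC)OC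
Why: Seyferth–Gilbert homologation with the Ohira–Bestmann reagent should convert the α-quaternary aldehyde, which cannot epimerise, into the terminal alkyne.

Step 8
Reactants: 16 (S)-4-Ar-4-methylhex-5-ynoic acid
Product: 18 (S)-4-Ar-4-methylhept-5-ynoic acid, via lithium acetylide carboxylate 17 (not isolated)
Conditions: n-BuLi (2.2 equiv), THF, −78 °C; MeI, −78 → 0 °C; aq HCl
Reagents that add atoms: iodomethane, CI
Why: Double deprotonation should give the carboxylate–acetylide dianion, whose carbon nucleophile is methylated (acetylide alkylation) to the internal alkyne that serves as the robust precursor of the diene.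

Step 9
Reactants: 18 (S)-4-Ar-4-methylhept-5-ynoic acid
Product: 19 (S)-4-(2-hydroxy-4-isopropyl-3,5-dimethoxyphenyl)-4-methylhept-5-ynoic acid
Conditions: 3 M HCl, THF, 45 °C
Reagents that add atoms: none
Why: Acid hydrolysis of the MOM acetal should liberate the 11-OH while the internal alkyne, the aryl methyl ethers and the acid are inert.

Step 10
Reactants: 19 phenol acid
Product: 20 (S)-8-isopropyl-7,9-dimethoxy-5-methyl-5-(prop-1-yn-1-yl)-4,5-dihydro-1-benzoxepin-2(3H)-one
Conditions: EDC·HCl, DMAP (cat.), CH2Cl2 (0.01 M), rt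
Reagents that add atoms: none
Why: Carbodiimide (Steglich-type) lactonisation, helped by the gem-disubstituted C10, should close the seven-membered aryl ester under non-acidic conditions that cannot trigger Friedel–Crafts acylation at C8.

Step 11
Reactants: 20 alkynyl lactone
Product: 21 (S)-8-isopropyl-7,9-dimethoxy-5-methyl-2-oxo-5-(prop-1-yn-1-yl)-2,3,4,5-tetrahydro-1-benzoxepine-6-carbaldehyde
Conditions: Cl2CHOMe, TiCl4, CH2Cl2, −78 → −30 °C; H2O
Reagents that add atoms: dichloromethyl methyl ether, COC(Cl)Cl; water, O
Why: Rieche formylation should take place at the only free arene position, C8, which is ortho and para to the two methoxy groups.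

Step 12
Reactants: 21 alkynyl aldehyde lactone
Product: 22 (S)-8-isopropyl-7,9-dimethoxy-5-methyl-5-(3-methylbuta-1,3-dien-2-yl)-2-oxo-2,3,4,5-tetrahydro-1-benzoxepine-6-carbaldehyde
Conditions: ethylene (3 bar), Grubbs II catalyst (10 mol%), toluene, 80 °C
Reagents that add atoms: ethylene, C=C
Why: Ethylene–alkyne cross (enyne) metathesis should convert the internal alkyne into the 2,3-disubstituted 1,3-diene under neutral conditions that tolerate the aldehyde and the aryl ester.

Step 13
Reactants: 22 dienyl aldehyde lactone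
Product: 23 tricyclic keto-lactone: 3-[(1S,2S)-8-hydroxy-6-isopropyl-5,7-dimethoxy-1-methyl-4-oxo-2-(prop-1-en-2-yl)-1,2,3,4-tetrahydronaphthalen-1-yl]propanoic acid lactonised onto the 8-OH
Conditions: Ni(cod)2 (10 mol%), 1,3-di-tert-butylimidazol-2-ylidene (10 mol%), toluene, 60 °C
Reagents that add atoms: none
Why: Proposed new method: Ni(0)–NHC should bind the C7 aldehyde (η2) and the C5=C6 end of the diene and undergo oxidative cyclisation that forms C6–C7 and an η3-allyl(alkoxo)nickel(II) species over C5–C4–C19; β-hydride elimination of the C7–H alkoxide then gives the ketone and an allylnickel hydride, which reductively eliminates C5–H and returns Ni(0), so the aldehyde is isomerised to the homoallylic ketone without added reductant or oxidant. The closest known reaction types are the Ni(0)/NHC-catalysed intramolecular alkene hydroacylation of o-allylbenzaldehydes through oxanickelacycles and the Ni-catalysed homoallylation of aldehydes with 1,3-dienes (bond to the diene terminus, hydrogen to the adjacent internal carbon); a redox-neutral cyclisation of a diene tethered through its 2-position has not been shown. Ring B is closed in a 6-endo-trig sense with respect to C5=C6, the C19 terminus being out of reach for a strain-free closure. C5 is the only new stereocentre: C7 and H add to the same face of C5=C6, and because the seven-membered lactone keeps C1 near the arene plane the reactive conformer must carry the C10 methyl axial on the forming ring, so a half-chair closure delivers H-5 anti to that methyl (isopropenyl equatorial and cis to CH3, as in the target). The step needs 1,2- rather than 1,4-hydrogen delivery, which the proximity of C5 to Ni–H in the five-membered chelate and the strain of the alternative tetrasubstituted isopropylidene alkene should secure, and it needs the aryl ester to survive, for which the base-free conditions and moderate temperature are chosen.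

Step 14
Reactants: 23 tricyclic keto-lactone
Product: 24 tricyclic phenol keto-lactone: 3-[(1S,2S)-5,8-dihydroxy-6-isopropyl-7-methoxy-1-methyl-4-oxo-2-(prop-1-en-2-yl)-1,2,3,4-tetrahydronaphthalen-1-yl]propanoic acid lactonised onto the 8-OH (5-OH free)
Conditions: MgI2·OEt2, toluene–Et2O, 60 °C; aq NH4Cl
Reagents that add atoms: none
Why: Chelation-controlled ether cleavage by MgI2 should remove only the methyl group peri to the C7 ketone (C14–OMe), leaving C12–OMe, the lactone and the alkene intact.

Step 15
Reactants: 24 tricyclic phenol keto-lactone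
Product: 25 3-[(1S,2S)-5,8-dihydroxy-6-isopropyl-7-methoxy-1-methyl-4-oxo-2-(prop-1-en-2-yl)-1,2,3,4-tetrahydronaphthalen-1-yl]propanoic acid (CNP0249049.1)
Conditions: LiOH, THF–H2O (degassed, Ar), 0 °C → rt; cold 1 M HCl to pH 3
Reagents that add atoms: lithium hydroxide, [Li+].[OH-]
Why: Saponification of the aryl ester should release the 11-OH and the carboxylic acid; C5 is β to the ketone and C10 is quaternary, so no stereocentre can epimerise, and exclusion of air protects the hydroquinone.

**Compound list**
1 | 1,3-dimethoxybenzene | COc1cccc(OC)c1 | starting material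
2 | (2,6-dimethoxyphenyl)lithium | [Li]c1c(OC)cccc1OC | intermediate
3 | 2-(2,6-dimethoxyphenyl)propan-2-ol | COc1cccc(OC)c1C(C)(C)O | intermediate
4 | 2-isopropyl-1,3-dimethoxybenzene | COc1cccc(OC)c1C(C)C | intermediate
5 | (3-isopropyl-2,4-dimethoxyphenyl)lithium | [Li]c1ccc(OC)c(C(C)C)c1OC | intermediate
6 | dimethyl (3-isopropyl-2,4-dimethoxyphenyl)boronate | COB(OC)c1ccc(OC)c(C(C)C)c1OC | intermediate
7 | 3-isopropyl-2,4-dimethoxyphenol | Oc1ccc(OC)c(C(C)C)c1OC | intermediate
8 | 2-isopropyl-1,3-dimethoxy-4-(methoxymethoxy)benzene | COCOc1ccc(OC)c(C(C)C)c1OC | intermediate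
9 | 3-methylcyclopent-2-en-1-one | CC1=CC(=O)CC1 | starting material
10 | [4-isopropyl-3,5-dimethoxy-2-(methoxymethoxy)phenyl]lithium | COCOc1c([Li])cc(OC)c(C(C)C)c1OC | intermediate
11 | [4-isopropyl-3,5-dimethoxy-2-(methoxymethoxy)phenyl]dimethylaluminium | COCOc1c([Al](C)C)cc(OC)c(C(C)C)c1OC | intermediate
12 | dimethylaluminium enolate of (S)-3-Ar-3-methylcyclopentanone (enolate towards C2) | COCOc1c(OC)c(C(C)C)c(OC)cc1[C@@]1(C)CCC(O[Al](C)C)=C1 | intermediate
13 | (S)-{[3-Ar-3-methylcyclopent-1-en-1-yl]oxy}trimethylsilane | COCOc1c(OC)c(C(C)C)c(OC)cc1[C@@]1(C)CCC(O[Si](C)(C)C)=C1 | intermediate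
14 | trimethylsilyl (R)-4-Ar-4-methyl-5-oxopentanoate | COCOc1c(OC)c(C(C)C)c(OC)cc1[C@@](C=O)(C)CCC(=O)O[Si](C)(C)C | intermediate
15 | (R)-4-Ar-4-methyl-5-oxopentanoic acid | COCOc1c(OC)c(C(C)C)c(OC)cc1[C@@](C=O)(C)CCC(=O)O | intermediate
16 | (S)-4-Ar-4-methylhex-5-ynoic acid | COCOc1c(OC)c(C(C)C)c(OC)cc1[C@@](C#C)(C)CCC(=O)O | intermediate
17 | dilithium salt of 16 (lithium carboxylate, lithium acetylide) | COCOc1c(OC)c(C(C)C)c(OC)cc1[C@@](C#C[Li])(C)CCC(=O)O[Li] | intermediate
18 | (S)-4-Ar-4-methylhept-5-ynoic acid | COCOc1c(OC)c(C(C)C)c(OC)cc1[C@@](C#CC)(C)CCC(=O)O | intermediate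
19 | (S)-4-(2-hydroxy-4-isopropyl-3,5-dimethoxyphenyl)-4-methylhept-5-ynoic acid | Oc1c(OC)c(C(C)C)c(OC)cc1[C@@](C#CC)(C)CCC(=O)O | intermediate
20 | (S)-8-isopropyl-7,9-dimethoxy-5-methyl-5-(prop-1-yn-1-yl)-4,5-dihydro-1-benzoxepin-2(3H)-one | O=C1CC[C@](C#CC)(C)c2cc(OC)c(C(C)C)c(OC)c2O1 | intermediate
21 | (S)-8-isopropyl-7,9-dimethoxy-5-methyl-2-oxo-5-(prop-1-yn-1-yl)-2,3,4,5-tetrahydro-1-benzoxepine-6-carbaldehyde | O=C1CC[C@](C#CC)(C)c2c(C=O)c(OC)c(C(C)C)c(OC)c2O1 | intermediate
22 | (S)-8-isopropyl-7,9-dimethoxy-5-methyl-5-(3-methylbuta-1,3-dien-2-yl)-2-oxo-2,3,4,5-tetrahydro-1-benzoxepine-6-carbaldehyde | O=C1CC[C@](C(=C)C(C)=C)(C)c2c(C=O)c(OC)c(C(C)C)c(OC)c2O1 | intermediate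
23 | (1S,2S)-tricyclic keto-lactone (5,7-dimethoxy; acid lactonised onto 8-OH) | C=C(C)[C@@H]1CC(=O)c2c(OC)c(C(C)C)c(OC)c3OC(=O)CC[C@]1(C)c23 | intermediate
24 | (1S,2S)-tricyclic phenol keto-lactone (5-OH, 7-OMe; acid lactonised onto 8-OH) | C=C(C)[C@@H]1CC(=O)c2c(O)c(C(C)C)c(OC)c3OC(=O)CC[C@]1(C)c23 | intermediate
25 | 3-[(1S,2S)-5,8-dihydroxy-6-isopropyl-7-methoxy-1-methyl-4-oxo-2-(prop-1-en-2-yl)-1,2,3,4-tetrahydronaphthalen-1-yl]propanoic acid | C=C(C)[C@@H]1CC(=O)c2c(O)c(C(C)C)c(OC)c(O)c2[C@@]1(C)CCC(=O)O | target

**Total step count:** 15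
**Longest linear sequence:** 15 steps (from 1,3-dimethoxybenzene; 3-methylcyclopent-2-en-1-one enters in step 5)

**Steps most likely to fail**

Step 13 (proposed new method). The allylnickel hydride may deliver hydrogen to the distal terminus C19, giving the isopropylidene isomer. The allyl alkoxide may instead close a C–O bond (formal oxa-[4+2]). Ni(0) may insert into the acyl C–O bond of the aryl ester, or the aldehyde may dimerise. The fallback uses known reductive chemistry and sets out from 22. Ni(acac)2 (cat.) with Et3B in THF at rt should effect the reductive diene–aldehyde cyclisation (homoallylation: bond to the diene terminus C6, hydrogen to C5 on the same face). It should give the benzylic alcohol lactone F1 as a mixture at C7. Dess–Martin oxidation of F1 comes back to the route at 23.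

Step 5. Aryl transfer from the hindered ortho-alkoxy aryl-aluminium may be slow, so that methyl transfer or 1,2-addition competes. Enantioselectivity may be eroded, and the enolate regiochemistry may be lost by hydrolysis of the silyl enol ether. The fallback sets out from 8 and builds C10 with the aryl group on the electrophile. Ortho-lithiation of 8 and acylation with N-methoxy-N-methylacetamide should give the aryl methyl ketone F2. Horner–Wadsworth–Emmons olefination with triethyl phosphonoacetate gives the (E)-enoate F3, and DIBAL-H reduction gives the allylic alcohol F4. Diethyl chlorophosphate converts it into the allylic phosphate F5. NHC–Cu-catalysed enantioselective SN2' substitution with diisobutyl(prop-1-ynyl)aluminium should give the quaternary 1,4-enyne F6. Chemoselective hydroboration of its vinyl group with 9-BBN gives the alkylborane F7. Cu-catalysed carboxylation of F7 with CO2 (LiOMe) comes back to the route at 18.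

Step 11. Electrophilic attack at C8 may be retarded by the adjacent quaternary centre, and TiCl4 may meanwhile activate the alkyne or cleave an ether. The fallback sets out from 20 and uses a smaller electrophile at the alcohol oxidation level. Chloromethylation (MOMCl, ZnCl2, CH2Cl2) should give the benzylic chloride F8. Oxidation of F8 with N-methylmorpholine N-oxide in MeCN comes back to the route at 21.

**Further compounds**
F1 | step 13 | C7 carbinol of 23 (4-hydroxy instead of 4-oxo in naphthalene numbering; both C7 epimers) | C=C(C)[C@@H]1CC(O)c2c(OC)c(C(C)C)c(OC)c3OC(=O)CC[C@]1(C)c23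
F2 | step 5 | 1-[4-isopropyl-3,5-dimethoxy-2-(methoxymethoxy)phenyl]ethan-1-one | COCOc1c(OC)c(C(C)C)c(OC)cc1C(C)=O
F3 | step 5 | ethyl (E)-3-Ar-but-2-enoate | COCOc1c(OC)c(C(C)C)c(OC)cc1/C(C)=C/C(=O)OCC
F4 | step 5 | (E)-3-Ar-but-2-en-1-ol | COCOc1c(OC)c(C(C)C)c(OC)cc1/C(C)=C/CO
F5 | step 5 | (E)-3-Ar-but-2-en-1-yl diethyl phosphate | COCOc1c(OC)c(C(C)C)c(OC)cc1/C(C)=C/COP(=O)(OCC)OCC
F6 | step 5 | 1-[(S)-3-methylhex-1-en-4-yn-3-yl]-4-isopropyl-3,5-dimethoxy-2-(methoxymethoxy)benzene | COCOc1c(OC)c(C(C)C)c(OC)cc1[C@@](C#CC)(C)C=C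
F7 | step 5 | 9-[(S)-3-Ar-3-methylhex-4-yn-1-yl]-9-borabicyclo[3.3.1]nonane | COCOc1c(OC)c(C(C)C)c(OC)cc1[C@@](C#CC)(C)CCB1C2CCCC1CCC2
F8 | step 11 | (S)-6-(chloromethyl)-8-isopropyl-7,9-dimethoxy-5-methyl-5-(prop-1-yn-1-yl)-4,5-dihydro-1-benzoxepin-2(3H)-one | O=C1CC[C@](C#CC)(C)c2c(CCl)c(OC)c(C(C)C)c(OC)c2O1
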